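**Retrosynthetic overview**
1. The last bond made is C5–C6 of the side chain. A ligand-controlled Ni/Cr alkenylation joins a C11 furan aldehyde (fragment A) to a C11 iodoalkenyl hydroxy lactone (fragment B) and sets C6 as S.
2. The lactone of fragment B comes from a Baeyer-Villiger ring expansion (four- to five-membered ring, C-to-O 1,2-shift with retention) of an alpha-quaternary beta-hydroxy cyclobutanone.
3. That cyclobutanone comes from a new catalytic asymmetric Mukaiyama aldol between the enol silane of 2-methylcyclobutanone and (E)-5-iodo-4-methylpent-4-enal. This step sets the carbinol centre (R) and the quaternary centre (S).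
4. Fragment A comes from but-3-yn-1-ol by carboalumination/vinylation, diene hydroboration/B-alkyl Suzuki coupling with 3-bromofuran, and oxidation.
5. Rings: the furan is bought intact. The four-membered ring is bought and expanded to the lactone in step 8. No other ring is made.

Assumption: racemic 2-methylcyclobutan-1-one, 3-bromofuran and vinyl bromide (THF solution) are taken as catalogue chemicals, and the enantiomer of each chiral controller (IDPi acid, chromium ligand) is fixed in a test run.

**Step 1**
Reactants: 1 but-3-yn-1-ol; 2 vinyl bromide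
Product: 4 (3E)-3-methylhexa-3,5-dien-1-ol, via alkenylalane 3 (not isolated)
Conditions: Me3Al (3 equiv), Cp2ZrCl2 (25 mol%), CH2Cl2, 0 °C to rt; then 2 (1 M in THF), Pd(PPh3)4 (5 mol%), ZnCl2 (20 mol%), rt; 1 M aq HCl work-up
Reagents that add atoms: trimethylaluminium, C[Al](C)C
Why: Negishi zirconium-catalysed carboalumination adds CH3 and Al syn across the alkyne with Al on the terminal carbon, and the Pd/Zn co-catalysed cross-coupling vinylates the alkenylalane with retention, which fixes the E trisubstituted alkene.

**Step 2**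
Reactants: 4 (3E)-3-methylhexa-3,5-dien-1-ol; 5 3-bromofuran
Product: 7 (3E)-6-(furan-3-yl)-3-methylhex-3-en-1-ol, via B-alkyl-9-BBN adduct 6 (not isolated)
Conditions: 9-BBN (2.2 equiv), THF, 0 °C to rt; then 5, PdCl2(dppf) (5 mol%), 3 M aq NaOH, THF, 60 °C
Reagents that add atoms: none
Why: 9-BBN hydroborates only the monosubstituted terminus of the diene (anti-Markovnikov, trisubstituted alkene untouched), and the B-alkyl Suzuki-Miyaura coupling joins the primary borane to C3 of the furan without changing the alkene geometry.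

**Step 3**
Reactants: 7 (3E)-6-(furan-3-yl)-3-methylhex-3-en-1-ol
Product: 8 (3E)-6-(furan-3-yl)-3-methylhex-3-enal
Conditions: Dess-Martin periodinane (1.2 equiv), NaHCO3 (3 equiv), CH2Cl2, 0 °C, 1 h; used at once
Reagents that add atoms: none
Why: The buffered Dess-Martin oxidation is neutral and fast, so the beta,gamma-unsaturated aldehyde forms without alkene migration into conjugation and without harm to the furan.

**Step 4**
Reactants: 9 pent-4-yn-1-ol
Product: 11 (4E)-5-iodo-4-methylpent-4-en-1-ol, via alkenylalane 10 (not isolated)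
Conditions: Me3Al (3 equiv), Cp2ZrCl2 (25 mol%), CH2Cl2, 0 °C to rt; then I2 (1.3 equiv), THF, −30 °C
Reagents that add atoms: trimethylaluminium, C[Al](C)C; iodine, [I][I]
Why: Negishi carboalumination (syn, Al terminal) followed by iodinolysis of the C–Al bond with retention gives the E iodoalkene as a single regio- and stereoisomer.

**Step 5**
Reactants: 11 (4E)-5-iodo-4-methylpent-4-en-1-ol
Product: 12 (4E)-5-iodo-4-methylpent-4-enal
Conditions: TEMPO (10 mol%), PhI(OAc)2 (1.1 equiv), CH2Cl2, rt
Reagents that add atoms: none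
Why: The oxoammonium (TEMPO) oxidation stops at the aldehyde and leaves the iodoalkene alone.

**Step 6**
Reactants: 13 2-methylcyclobutan-1-one (racemic)
Product: 14 trimethyl[(2-methylcyclobut-1-en-1-yl)oxy]silane
Conditions: Me3SiOTf (1.1 equiv), Et3N (1.3 equiv), CH2Cl2, 0 °C to rt; fractional distillation
Reagents that add atoms: trimethylsilyl trifluoromethanesulfonate, C[Si](C)(C)OS(=O)(=O)C(F)(F)F
Why: Soft enolisation/silylation is reversible through the silyloxocarbenium ion, so the more substituted, more stable tetrasubstituted enol silane dominates, and the stereocentre of racemic 13 is erased.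

**Step 7**
Reactants: 12 (4E)-5-iodo-4-methylpent-4-enal; 14 trimethyl[(2-methylcyclobut-1-en-1-yl)oxy]silane
Product: 16 (2S)-2-[(1R,4E)-1-hydroxy-5-iodo-4-methylpent-4-en-1-yl]-2-methylcyclobutan-1-one, via silyl ether 15 (not isolated)
Conditions: confined BINOL-derived N-triflyl imidodiphosphorimidate acid (IDPi, 2 mol%, enantiomer matched to Si-face attack on 12), 14 (1.3 equiv), toluene, −78 °C; then 1 M aq HCl, THF, 0 °C
Reagents that add atoms: none
Why: Proposed new method: the IDPi acid is silylated in situ by 14, and the Me3Si+/IDPi− ion pair activates 12 as a silyloxocarbenium ion held in the chiral anion pocket; the strained, electron-rich tetrasubstituted enol silane then adds through an open antiperiplanar transition state in which the aldehyde chain lies beside the splayed exocyclic methyl (C1–C2–CH3 about 133°) and the aldehyde H lies over the pinched ring CH2 (C1–C2–C3 about 94°), so the Si face of 12 meets the Re face of C2, and the C–C bond, the carbinol centre (R) and the quaternary centre (S) are set together before silyl transfer turns the catalyst over; the closest known reaction type is the silylium-based, counteranion-directed asymmetric Mukaiyama aldol addition of silyl ketene acetals and simple enol silanes, which has not been shown for a 2-alkylcyclobutanone enol silane that builds an alpha-quaternary centre.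

**Step 8**
Reactants: 16 (2S)-2-[(1R,4E)-1-hydroxy-5-iodo-4-methylpent-4-en-1-yl]-2-methylcyclobutan-1-one
Product: 17 (5S)-5-[(1R,4E)-1-hydroxy-5-iodo-4-methylpent-4-en-1-yl]-5-methyloxolan-2-one
Conditions: 30% aq H2O2 (3 equiv), AcOH, 0 °C to rt
Reagents that add atoms: hydrogen peroxide, OO
Why: In this Baeyer-Villiger ring expansion H2O2 adds to the strained ketone and, in the Criegee adduct, the quaternary carbon shifts from C to O with retention, so the four-membered ketone becomes the five-membered lactone with the C–O centre fixed as S, while the acidic medium blocks retro-aldol and the deactivated iodoalkene is not epoxidised.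

**Step 9**
Reactants: 17 (5S)-5-[(1R,4E)-1-hydroxy-5-iodo-4-methylpent-4-en-1-yl]-5-methyloxolan-2-one; 8 (3E)-6-(furan-3-yl)-3-methylhex-3-enal
Product: 19 (5S)-5-[(1R,4E,6S,8E)-11-(furan-3-yl)-1,6-dihydroxy-4,8-dimethylundeca-4,8-dien-1-yl]-5-methyloxolan-2-one, via alkenylchromium species 18 (not isolated)
Conditions: CrCl2 (4 equiv), tert-leucinol-derived oxazoline-methanesulfonamide ligand (4.4 equiv, enantiomer matched to Re-face attack on 8), Et3N (4.4 equiv), NiCl2 (5 mol%), 8 (1.5 equiv), THF, rt
Reagents that add atoms: none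
Why: In the asymmetric Nozaki-Hiyama-Kishi reaction zerovalent nickel inserts into the C–I bond and hands the alkenyl group to chromium with retention of the E geometry; the ligand-bound alkenylchromium (trivalent chromium) adds only to the aldehyde (lactone, free OH and furan untouched), and the ligand directs attack to the Re face, which sets C6 as S.

**Compound list**
1 | but-3-yn-1-ol | C#CCCO | starting material
2 | vinyl bromide | C=CBr | starting material
3 | dimethylaluminium (3E)-4-(dimethylalumanyl)-3-methylbut-3-en-1-olate | C[Al](C)OCC/C(C)=C/[Al](C)C | intermediate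
4 | (3E)-3-methylhexa-3,5-dien-1-ol | OCC/C(C)=C/C=C | intermediate
5 | 3-bromofuran | Brc1ccoc1 | starting material
6 | 9-[(3E)-6-(9-borabicyclo[3.3.1]nonan-9-yloxy)-4-methylhex-3-en-1-yl]-9-borabicyclo[3.3.1]nonane | C(C/C=C(\C)CCOB1C2CCCC1CCC2)B1C2CCCC1CCC2 | intermediate
7 | (3E)-6-(furan-3-yl)-3-methylhex-3-en-1-ol | OCC/C(C)=C/CCc1ccoc1 | intermediate
8 | (3E)-6-(furan-3-yl)-3-methylhex-3-enal | O=CC/C(C)=C/CCc1ccoc1 | intermediate
9 | pent-4-yn-1-ol | C#CCCCO | starting material
10 | dimethylaluminium (4E)-5-(dimethylalumanyl)-4-methylpent-4-en-1-olate | C[Al](C)OCCC/C(C)=C/[Al](C)C | intermediate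
11 | (4E)-5-iodo-4-methylpent-4-en-1-ol | OCCC/C(C)=C/I | intermediate
12 | (4E)-5-iodo-4-methylpent-4-enal | O=CCC/C(C)=C/I | intermediate
13 | 2-methylcyclobutan-1-one (racemic) | CC1CCC1=O | starting material
14 | trimethyl[(2-methylcyclobut-1-en-1-yl)oxy]silane | CC1=C(O[Si](C)(C)C)CC1 | intermediate
15 | (2S)-2-[(1R,4E)-5-iodo-4-methyl-1-(trimethylsilyloxy)pent-4-en-1-yl]-2-methylcyclobutan-1-one | I/C=C(\C)CC[C@@H](O[Si](C)(C)C)[C@]1(C)CCC1=O | intermediate
16 | (2S)-2-[(1R,4E)-1-hydroxy-5-iodo-4-methylpent-4-en-1-yl]-2-methylcyclobutan-1-one | I/C=C(\C)CC[C@@H](O)[C@]1(C)CCC1=O | intermediate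
17 | (5S)-5-[(1R,4E)-1-hydroxy-5-iodo-4-methylpent-4-en-1-yl]-5-methyloxolan-2-one | I/C=C(\C)CC[C@@H](O)[C@]1(C)CCC(=O)O1 | intermediate
18 | dichloro{(1E,5R)-5-hydroxy-2-methyl-5-[(2S)-2-methyl-5-oxooxolan-2-yl]pent-1-en-1-yl}chromium | Cl[Cr](Cl)/C=C(\C)CC[C@@H](O)[C@]1(C)CCC(=O)O1 | intermediate
19 | (5S)-5-[(1R,4E,6S,8E)-11-(furan-3-yl)-1,6-dihydroxy-4,8-dimethylundeca-4,8-dien-1-yl]-5-methyloxolan-2-one | C/C(=C\[C@@H](O)C/C(C)=C/CCc1ccoc1)CC[C@@H](O)[C@]1(C)CCC(=O)O1 | target

**Total step count:** 9. **Longest linear sequence:** 5 (steps 4, 5, 7, 8, 9).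

**Three steps most likely to fail**

Step 7 (the proposed new aldol) carries three risks: low syn/anti ratio, low ee, or sluggish addition of the hindered enol silane. The fallback sets out from 12 and comes back at 17.
- Isopropenylmagnesium bromide (THF, −78 °C) adds to 12 to give racemic (6E)-7-iodo-2,6-dimethylhepta-1,6-dien-3-ol F1.
- A Johnson-Claisen rearrangement (MeC(OEt)3, cat. EtCO2H, 135 °C) gives ethyl (4E,8E)-9-iodo-4,8-dimethylnona-4,8-dienoate F2.
- Shi epoxidation (D-fructose-derived ketone, KHSO5, K2CO3 buffer, MeCN–H2O, 0 °C) takes the electron-rich 4,5-alkene and leaves the iodoalkene. It gives ethyl 3-{(2R,3R)-3-[(3E)-4-iodo-3-methylbut-3-en-1-yl]-2-methyloxiran-2-yl}propanoate F3.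
- Catalytic camphorsulfonic acid in wet CH2Cl2 closes the lactone by 5-exo attack of the ester carbonyl at the tertiary epoxide carbon with inversion. This gives 17 with the same (1R,5S) relationship.

Step 9 (asymmetric Ni/Cr coupling) carries two risks: moderate facial control at a centre remote from the other two, and isomerisation of 8. The fallback sets out from 17 and 8 and comes back at 19.
- A ligand-free coupling (CrCl2, NiCl2 1 mol%, DMSO, rt) gives the C6-epimeric mixture (5S)-5-[(1R,4E,8E)-11-(furan-3-yl)-1,6-dihydroxy-4,8-dimethylundeca-4,8-dien-1-yl]-5-methyloxolan-2-one F4.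
- MnO2 (CH2Cl2, rt) oxidises only the allylic alcohol, giving the dienone (5S)-5-[(1R,4E,8E)-11-(furan-3-yl)-1-hydroxy-4,8-dimethyl-6-oxoundeca-4,8-dien-1-yl]-5-methyloxolan-2-one F5.
- Corey-Bakshi-Shibata reduction ((R)-Me-CBS oxazaborolidine, BH3·SMe2, THF, −40 °C, alkenyl as the large group) then sets C6 as S. The stereocentre now comes from a reduction and not from the C–C bond formation.

Step 6 (regiochemistry of the enol silane) carries the risk that the less substituted isomer contaminates 14. That isomer would react faster in step 7. The fallback sets out from 13 and comes back at 14.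
- Acid-catalysed bromination through the more substituted enol (Br2, cat. HBr, CHCl3, 0 °C) gives 2-bromo-2-methylcyclobutan-1-one F6.
- Reductive silylation (Zn, Me3SiCl, TMEDA, Et2O, rt) forms the zinc enolate only at the carbon that carried bromine and traps it on oxygen, so 14 is obtained regiospecifically.

**Further compounds**
F1 | step 7 | (6E)-7-iodo-2,6-dimethylhepta-1,6-dien-3-ol (racemic) | C=C(C)C(O)CC/C(C)=C/I
F2 | step 7 | ethyl (4E,8E)-9-iodo-4,8-dimethylnona-4,8-dienoate | CCOC(=O)CC/C(C)=C/CC/C(C)=C/I
F3 | step 7 | ethyl 3-{(2R,3R)-3-[(3E)-4-iodo-3-methylbut-3-en-1-yl]-2-methyloxiran-2-yl}propanoate | I/C=C(\C)CC[C@H]1O[C@]1(C)CCC(=O)OCC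
F4 | step 9 | (5S)-5-[(1R,4E,8E)-11-(furan-3-yl)-1,6-dihydroxy-4,8-dimethylundeca-4,8-dien-1-yl]-5-methyloxolan-2-one (C6 epimers) | C/C(=C\C(O)C/C(C)=C/CCc1ccoc1)CC[C@@H](O)[C@]1(C)CCC(=O)O1
F5 | step 9 | (5S)-5-[(1R,4E,8E)-11-(furan-3-yl)-1-hydroxy-4,8-dimethyl-6-oxoundeca-4,8-dien-1-yl]-5-methyloxolan-2-one | C/C(=C\C(=O)C/C(C)=C/CCc1ccoc1)CC[C@@H](O)[C@]1(C)CCC(=O)O1
F6 | step 6 | 2-bromo-2-methylcyclobutan-1-one | CC1(Br)CCC1=O
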